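The vessel is closed, stirred and held at constant temperature, and the next run must repeat whichever of the two recipes gives more bis adduct in the time set.

| setting | south | west |
|---|---|---|
| substrate | 20 mM | 20 mM |
| reagent | 1.50 equiv | 1.50 equiv |
| temperature | 50 °C | 25 °C |
| time | 80 s | 80 s |

    substrate + reagent → mono adduct (k1 = 2.6 /M/s, Ea1 = 65.0 kJ/mol)
    reagent + mono adduct → bis adduct (k2 = 5.9 /M/s, Ea2 = 63.0 kJ/mol)
    reagent + bis adduct → tris adduct (k3 = 0.28 /M/s, Ea3 = 47.0 kJ/mol)
    crystals ⇌ bis adduct, rate k4*(cs4 - [bis adduct]) while solid is left; crystals form when [bis adduct] > cs4 (cs4 = 0.31 mM, k4 = 1.2 /s)
    (constants at 50 °C)

- for bis adduct the crystals are counted in
- as a solid, counted per litre of solution: crystals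
- constants are those at 50 °C; use the activation energies for any other temperature

- the flask that comes out highest in amount of bis adduct, in percent of the substrate charged, or "all alike" when all lie within 1.5 percentage points (south / west / all alike)
- bis adduct at the end, in percent of the substrate charged, south
- bis adduct at the end, in percent of the substrate charged, west

Once crystals stand, they take up bis adduct, so dissolved bis adduct stands near its solubility of 0.31 mM. The third step is dropped from this reckoning because, with bis adduct at that solubility, it runs far slower per unit of reagent than the first step does at half the substrate charge, in south and in west. The logarithm of substrate then falls at the first constant times reagent, which integrates in closed form: the fraction left, x, is the exponential of minus that constant times the time integral of reagent. In west this gives 2.03 M·s as the halving exposure, the time integral of reagent that halves substrate; south needs 0.267 M·s.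

Dividing the second step by the first removes reagent. Mono adduct, as a fraction of the charge, is then x minus x to the power s, divided by s minus one, where s is the selectivity factor: 2.27 in south and 2.42 in west. At halving, bis adduct stands at 26.9% in south and 27.9% in west, so at that conversion west holds 1.00 percentage point more.

Reagent falls from 30.0 mM by one unit per substrate converted and one more per bis adduct formed. Its mean up to halving in west is 22.2 mM. The halving time in west is therefore 91.3 s, longer than the 80 s allowed, while in south it is 12.0 s. The same mean over the whole west run leaves substrate at 54.5% and bis adduct at 23.3%. South holds its 26.9% at a reckoned halving inside the run, which is more than the 23.3% reckoned for the end of west. Beyond that point the reckoning gives south a ceiling of 75.0%, from reagent, the limiting reagent, at 1.50 equiv against the two equivalents bis adduct takes. The next run therefore goes with the south recipe.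

The forecast names south, with 63.8% there and 23.4% in west, on the ground that crystallisation “nearly shuts off step 3”.

The simulation gives 63.9% in south and 23.4% in west, so south comes out highest. South reaches 50 percent conversion at 12.5 s, far inside its 80 s, whereas west, with its exposure of 2.03 M·s and a halving time reckoned beyond the end of the run, stops with 54.2% of its substrate left and with less bis adduct than the 27.7% it holds at 50 percent conversion. A flask otherwise like west but with 2.50 equiv of reagent takes the same exposure in a reckoned halving time of 48.0 s, shorter than 80 s, and it ends with 36% of its substrate left and bis adduct at 44.4%.

The constants used here stand for no real mixture; what happens was integrated by code.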